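**Retrosynthetic overview**
- Target ⇐ macrocyclic ketone (C=O → C=CH2) ⇐ macrocyclic (4R)-aldehyde + homoprenyl Grignard reagent, then oxidation.
- Macrocyclic aldehyde ⇐ open-chain acetoxy-enoate aldehyde by closing C1–C14. Zerovalent palladium ionises the allylic acetate and a chiral enamine of the terminal aldehyde captures it, mirroring the C1–C14 closure of the geranylfarnesyl cation and setting 4R.
- Open-chain aldehyde ⇐ Still–Gennari olefination (Z-enoate) of an α-alkylated phosphonoacetate with 2-oxoethyl acetate; the phosphonate ⇐ C-alkylation with a (3E,7Z)-dienol.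
- Dienol ⇐ B-alkyl Suzuki coupling of a Z-diene (carbocupration of propyne, then vinylation) with (3E)-4-iodopent-3-en-1-ol (hydrozirconation of pent-3-yn-1-ol).
- Ring order: one 14-membered carbocycle only, closed in step 7.

Assumption: open-chain positions are called C1 to C15, counted from the acetoxy-bearing carbon to the formyl carbon of the cyclisation substrate (ring closure C1–C14); ring locants follow the IUPAC names below, where the stereocentre is C4.

**Step 1**
Reactants: 1 4-chloro-1,1-dimethoxybutane; 2 propyne; 3 bromoethene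
Product: 8 (3Z)-8,8-dimethoxy-4-methylocta-1,3-diene, via Grignard reagent 4 (not isolated), via alkylcopper 5 (not isolated), via alkenylcopper 6 (not isolated), via alkenylzinc bromide 7 (not isolated)
Conditions: Mg, THF, 55 °C; CuBr·SMe2, Et2O–Me2S, −45 °C; 2, −25 °C; ZnBr2, THF, −20 °C; 3, Pd(PPh3)4 (3 mol %), 0 → 20 °C
Reagents that add atoms: none
Why: Normant carbocupration adds the alkylcopper syn across propyne with copper on the terminal carbon, so chain and metal are cis, and transmetalation to zinc followed by Pd-catalysed Negishi-type vinylation keeps that geometry and gives the Z-trisubstituted alkene.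

**Step 2**
Reactants: 9 pent-3-yn-1-ol
Product: 11 (3E)-4-iodopent-3-en-1-ol, via alkenylzirconium alkoxide 10 (not isolated)
Conditions: Cp2Zr(H)Cl (2.5 equiv), THF, 45 °C; I2, 0 °C
Reagents that add atoms: iodine, [I][I]
Why: Hydrozirconation–iodination: Zr–H adds syn and, with excess reagent, the metal settles on the less hindered methyl-bearing alkyne carbon, and iodinolysis with retention gives the E-vinyl iodide.

**Step 3**
Reactants: 8 (3Z)-8,8-dimethoxy-4-methylocta-1,3-diene; 11 (3E)-4-iodopent-3-en-1-ol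
Product: 13 (3E,7Z)-12,12-dimethoxy-4,8-dimethyldodeca-3,7-dien-1-ol, via alkylborane 12 (not isolated)
Conditions: 8, 9-BBN, THF, 0 → 20 °C; then 11, Pd(dppf)Cl2 (5 mol %), AsPh3, aq. K3PO4, DMF, 20 °C
Reagents that add atoms: none
Why: 9-BBN hydroborates only the terminal CH2 of the monosubstituted vinyl group, and the B-alkyl Suzuki–Miyaura coupling joins the sp3 and sp2 carbons with retention of both alkene geometries.

**Step 4**
Reactants: 13 (3E,7Z)-12,12-dimethoxy-4,8-dimethyldodeca-3,7-dien-1-ol; 14 methyl [bis(2,2,2-trifluoroethoxy)phosphoryl]acetate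
Product: 15 methyl (5E,9Z)-2-[bis(2,2,2-trifluoroethoxy)phosphoryl]-14,14-dimethoxy-6,10-dimethyltetradeca-5,9-dienoate (racemic at C2)
Conditions: Bu3P=CHCN (1.5 equiv), toluene, 100 °C
Reagents that add atoms: none
Why: Tsunoda-type Mitsunobu C-alkylation: the ylide deprotonates the acidic phosphonoacetate and turns the primary alcohol into an alkoxyphosphonium leaving group, so SN2 displacement gives the mono-alkylated phosphonate without touching the alkenes or the acetal.

**Step 5**
Reactants: 15 methyl (5E,9Z)-2-[bis(2,2,2-trifluoroethoxy)phosphoryl]-14,14-dimethoxy-6,10-dimethyltetradeca-5,9-dienoate; 16 2-oxoethyl acetate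
Product: 18 methyl (2Z,5E,9Z)-2-(2-acetoxyethylidene)-14,14-dimethoxy-6,10-dimethyltetradeca-5,9-dienoate, via potassium phosphonate carbanion 17 (not isolated)
Conditions: KN(SiMe3)2, 18-crown-6, THF, −78 °C; then 16, −78 °C
Reagents that add atoms: none
Why: Still–Gennari olefination: the electron-poor trifluoroethyl phosphonate under dissociating conditions eliminates quickly from the kinetic adduct and places the CH2OAc group cis to the ester (Z).

**Step 6**
Reactants: 18 methyl (2Z,5E,9Z)-2-(2-acetoxyethylidene)-14,14-dimethoxy-6,10-dimethyltetradeca-5,9-dienoate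
Product: 19 methyl (2Z,5E,9Z)-2-(2-acetoxyethylidene)-6,10-dimethyl-14-oxotetradeca-5,9-dienoate
Conditions: PPTS (10 mol %), THF–H2O (4:1), 45 °C
Reagents that add atoms: water, O
Why: Mild acid-catalysed acetal hydrolysis unmasks the aldehyde while the allylic acetate, the Z-enoate and the trisubstituted alkenes stay intact.

**Step 7**
Reactants: 19 methyl (2Z,5E,9Z)-2-(2-acetoxyethylidene)-6,10-dimethyl-14-oxotetradeca-5,9-dienoate
Product: 22 methyl (1Z,4R,7Z,11E)-4-formyl-7,11-dimethylcyclotetradeca-1,7,11-triene-1-carboxylate, via enamine 20 (not isolated), via iminium acetate 21 (not isolated)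
Conditions: Pd(PPh3)4 (10 mol %), (S)-2-[diphenyl(trimethylsilyloxy)methyl]pyrrolidine (30 mol %), DMF–DMSO (1:1), 0 → 20 °C, syringe-pump addition of 19 over 24 h to 2 mM
Reagents that add atoms: none
Why: Proposed new method: a macrocyclic version of the Pd/amine dual-catalytic Tsuji–Trost α-allylation of aldehydes (known intermolecularly and for five- and six-membered rings), in which zerovalent palladium ionises the ester-activated allylic acetate to an allyl cation equivalent that is attacked at its unsubstituted terminus C1 by the C14=C15 π bond of E-enamine 20, whose C(Ph)2OSiMe3 group blocks one face so that the (S)-amine gives 4R, while high dilution favours the strain-free 14-membered ring and hydrolysis of iminium 21 returns the amine.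

**Step 8**
Reactants: 22 methyl (1Z,4R,7Z,11E)-4-formyl-7,11-dimethylcyclotetradeca-1,7,11-triene-1-carboxylate; 23 5-bromo-2-methylpent-2-ene
Product: 25 methyl (1Z,4R,7Z,11E)-4-(1-hydroxy-5-methylhex-4-en-1-yl)-7,11-dimethylcyclotetradeca-1,7,11-triene-1-carboxylate (both carbinol epimers), via Grignard reagent 24 (not isolated)
Conditions: 23, Mg, THF, 40 °C; then 22, THF, −78 °C; aq. NH4Cl
Reagents that add atoms: none
Why: Grignard addition: at −78 °C the aldehyde is far more electrophilic than the hindered conjugated methyl ester, the α-centre is not touched, and the new carbinol centre is erased in the next step.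

**Step 9**
Reactants: 25 methyl (1Z,4R,7Z,11E)-4-(1-hydroxy-5-methylhex-4-en-1-yl)-7,11-dimethylcyclotetradeca-1,7,11-triene-1-carboxylate
Product: 26 methyl (1Z,4R,7Z,11E)-7,11-dimethyl-4-(5-methylhex-4-enoyl)cyclotetradeca-1,7,11-triene-1-carboxylate
Conditions: Dess–Martin periodinane, CH2Cl2, 0 → 20 °C
Reagents that add atoms: none
Why: Dess–Martin oxidation is mild and non-basic, so the secondary alcohol becomes the ketone without epimerising the adjacent 4R centre or isomerising the Z-enoate.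

**Step 10**
Reactants: 26 methyl (1Z,4R,7Z,11E)-7,11-dimethyl-4-(5-methylhex-4-enoyl)cyclotetradeca-1,7,11-triene-1-carboxylate
Product: 27 methyl (1Z,4R,7Z,11E)-7,11-dimethyl-4-(6-methylhepta-1,5-dien-2-yl)cyclotetradeca-1,7,11-triene-1-carboxylate
Conditions: Zn, CH2Br2, TiCl4, THF, −40 → 5 °C (reagent pre-formed); then 26, CH2Cl2, 20 °C
Reagents that add atoms: dibromomethane, BrCBr
Why: Takai–Lombardo methylenation: the non-basic gem-dizinc/titanium reagent converts hindered enolisable ketones into 1,1-disubstituted alkenes without epimerisation and leaves the ester alone, which completes the exocyclic alkene of the target.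

**Compound list**
1 | 4-chloro-1,1-dimethoxybutane | COC(CCCCl)OC | starting material
2 | propyne | CC#C | starting material
3 | bromoethene (vinyl bromide) | C=CBr | starting material
4 | (4,4-dimethoxybutyl)magnesium chloride | COC(CCC[Mg]Cl)OC | intermediate
5 | (4,4-dimethoxybutyl)copper | COC(CCC[Cu])OC | intermediate
6 | [(1Z)-6,6-dimethoxy-2-methylhex-1-en-1-yl]copper | COC(CCC/C(C)=C\[Cu])OC | intermediate
7 | bromo[(1Z)-6,6-dimethoxy-2-methylhex-1-en-1-yl]zinc | COC(CCC/C(C)=C\[Zn]Br)OC | intermediate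
8 | (3Z)-8,8-dimethoxy-4-methylocta-1,3-diene | COC(CCC/C(C)=C\C=C)OC | intermediate
9 | pent-3-yn-1-ol | CC#CCCO | starting material
10 | [(2E)-5-{[chlorobis(cyclopentadienyl)zirconio]oxy}pent-2-en-2-yl]chlorobis(cyclopentadienyl)zirconium | C/C(=C\CCO[Zr](Cl)(C1C=CC=C1)C1C=CC=C1)[Zr](Cl)(C1C=CC=C1)C1C=CC=C1 | intermediate
11 | (3E)-4-iodopent-3-en-1-ol | C/C(I)=C\CCO | intermediate
12 | 9-[(3Z)-8,8-dimethoxy-4-methyloct-3-en-1-yl]-9-borabicyclo[3.3.1]nonane | COC(CCC/C(C)=C\CCB1C2CCCC1CCC2)OC | intermediate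
13 | (3E,7Z)-12,12-dimethoxy-4,8-dimethyldodeca-3,7-dien-1-ol | OCC/C=C(\C)CC/C=C(/C)CCCC(OC)OC | intermediate
14 | methyl [bis(2,2,2-trifluoroethoxy)phosphoryl]acetate | COC(=O)CP(=O)(OCC(F)(F)F)OCC(F)(F)F | starting material
15 | methyl (5E,9Z)-2-[bis(2,2,2-trifluoroethoxy)phosphoryl]-14,14-dimethoxy-6,10-dimethyltetradeca-5,9-dienoate (racemic at C2) | COC(=O)C(CC/C=C(\C)CC/C=C(/C)CCCC(OC)OC)P(=O)(OCC(F)(F)F)OCC(F)(F)F | intermediate
16 | 2-oxoethyl acetate | CC(=O)OCC=O | starting material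
17 | potassium salt of the C2 carbanion of 15 | [K+].COC(=O)[C-](CC/C=C(\C)CC/C=C(/C)CCCC(OC)OC)P(=O)(OCC(F)(F)F)OCC(F)(F)F | intermediate
18 | methyl (2Z,5E,9Z)-2-(2-acetoxyethylidene)-14,14-dimethoxy-6,10-dimethyltetradeca-5,9-dienoate | CC(=O)OC/C=C(\C(=O)OC)CC/C=C(\C)CC/C=C(/C)CCCC(OC)OC | intermediate
19 | methyl (2Z,5E,9Z)-2-(2-acetoxyethylidene)-6,10-dimethyl-14-oxotetradeca-5,9-dienoate | CC(=O)OC/C=C(\C(=O)OC)CC/C=C(\C)CC/C=C(/C)CCCC=O | intermediate
20 | methyl (2Z,5E,9Z,13E)-2-(2-acetoxyethylidene)-14-[(2S)-2-{diphenyl[(trimethylsilyl)oxy]methyl}pyrrolidin-1-yl]-6,10-dimethyltetradeca-5,9,13-trienoate | CC(=O)OC/C=C(\C(=O)OC)CC/C=C(\C)CC/C=C(/C)CC/C=C/N1CCC[C@H]1C(c1ccccc1)(c1ccccc1)O[Si](C)(C)C | intermediate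
21 | (2S)-2-{diphenyl[(trimethylsilyl)oxy]methyl}-1-{[(1R,3Z,7E,11Z)-4-(methoxycarbonyl)-8,12-dimethylcyclotetradeca-3,7,11-trien-1-yl]methylidene}pyrrolidin-1-ium acetate | C(=[N+]2CCC[C@H]2C(c2ccccc2)(c2ccccc2)O[Si](C)(C)C)[C@H]1C/C=C(\C(=O)OC)CC/C=C(\C)CC/C=C(/C)CC1.CC(=O)[O-] | intermediate
22 | methyl (1Z,4R,7Z,11E)-4-formyl-7,11-dimethylcyclotetradeca-1,7,11-triene-1-carboxylate | O=C[C@H]1C/C=C(\C(=O)OC)CC/C=C(\C)CC/C=C(/C)CC1 | intermediate
23 | 5-bromo-2-methylpent-2-ene | CC(C)=CCCBr | starting material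
24 | (4-methylpent-3-en-1-yl)magnesium bromide | CC(C)=CCC[Mg]Br | intermediate
25 | methyl (1Z,4R,7Z,11E)-4-(1-hydroxy-5-methylhex-4-en-1-yl)-7,11-dimethylcyclotetradeca-1,7,11-triene-1-carboxylate (both carbinol epimers) | CC(C)=CCCC(O)[C@H]1C/C=C(\C(=O)OC)CC/C=C(\C)CC/C=C(/C)CC1 | intermediate
26 | methyl (1Z,4R,7Z,11E)-7,11-dimethyl-4-(5-methylhex-4-enoyl)cyclotetradeca-1,7,11-triene-1-carboxylate | CC(C)=CCCC(=O)[C@H]1C/C=C(\C(=O)OC)CC/C=C(\C)CC/C=C(/C)CC1 | intermediate
27 | methyl (1Z,4R,7Z,11E)-7,11-dimethyl-4-(6-methylhepta-1,5-dien-2-yl)cyclotetradeca-1,7,11-triene-1-carboxylate (CNP0163659.2) | C=C(CCC=C(C)C)[C@H]1C/C=C(\C(=O)OC)CC/C=C(\C)CC/C=C(/C)CC1 | target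

**Step count and risks**
Total step count: 10. Longest linear sequence: 9 steps (1 → 8 → 13 → 15 → 18 → 19 → 22 → 25 → 26 → 27); step 2 is the only side branch.

The three steps most likely to fail:

Step 7 (ring closure). Risks are oligomerisation, syn/anti scrambling of the ester-bearing allyl fragment (loss of the 1Z geometry), and eroded ee. The fallback sets out from 19 and returns at 26.
- 19 is oxidised (NaClO2, NaH2PO4, 2-methylbut-2-ene, t-BuOH–H2O) to (5Z,9E,13Z)-15-(acetyloxy)-13-(methoxycarbonyl)-5,9-dimethylpentadeca-5,9,13-trienoic acid F1.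
- F1 is coupled (PivCl, Et3N, LiCl, THF) with (4S)-4-benzyl-1,3-oxazolidin-2-one to methyl (2Z,5E,9Z)-2-(2-acetoxyethylidene)-14-[(4S)-4-benzyl-2-oxo-1,3-oxazolidin-3-yl]-6,10-dimethyl-14-oxotetradeca-5,9-dienoate F2.
- The sodium enolate of F2 (NaN(SiMe3)2, THF, −78 °C; the imide α-CH2 is the most acidic site) is closed onto C1 with Pd(PPh3)4 at high dilution. This is an auxiliary-controlled Tsuji–Trost alkylation in which the benzyl group shields one enolate face and gives 4R, forming methyl (1Z,4R,7Z,11E)-4-{[(4S)-4-benzyl-2-oxo-1,3-oxazolidin-3-yl]carbonyl}-7,11-dimethylcyclotetradeca-1,7,11-triene-1-carboxylate F3.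
- LiSEt (THF, 0 °C) gives methyl (1Z,4R,7Z,11E)-4-[(ethylsulfanyl)carbonyl]-7,11-dimethylcyclotetradeca-1,7,11-triene-1-carboxylate F4.
- Fukuyama coupling (PdCl2(PPh3)2, toluene) with (4-methylpent-3-en-1-yl)zinc chloride F5, made from Grignard reagent 24 and ZnCl2, gives ketone 26.

Step 1 (four-stage one-pot organocopper sequence with an acetal-bearing Grignard reagent made from a chloride). The fallback sets out from 1 and returns at 8.
- 1 is converted with NaI (acetone, reflux) into 4-iodo-1,1-dimethoxybutane F6 and then with zinc dust (LiCl, THF) into (4,4-dimethoxybutyl)zinc iodide F7.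
- F7 is joined by Negishi coupling (Pd(PPh3)4, THF) to (3Z)-4-iodopenta-1,3-diene F8, which is made from acrolein by Stork–Zhao-type olefination with the ylide of (1-iodoethyl)triphenylphosphonium iodide (NaN(SiMe3)2, THF, −78 °C).
- The Z geometry then comes from the Wittig step instead of the carbometalation, and the stereoretentive coupling gives 8.

Step 4 (Mitsunobu-type C-alkylation of a phosphonoacetate). The fallback sets out from 13 and returns at 15.
- 13 is converted (I2, PPh3, imidazole, CH2Cl2) into (3E,7Z)-1-iodo-12,12-dimethoxy-4,8-dimethyldodeca-3,7-diene F9.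
- F9 alkylates the sodium salt of 14 (NaH, DMSO, 20 °C) in a classical SN2 reaction to give 15.

**Further compounds**
F1 | step 7 | (5Z,9E,13Z)-15-(acetyloxy)-13-(methoxycarbonyl)-5,9-dimethylpentadeca-5,9,13-trienoic acid | CC(=O)OC/C=C(\C(=O)OC)CC/C=C(\C)CC/C=C(/C)CCCC(=O)O
F2 | step 7 | methyl (2Z,5E,9Z)-2-(2-acetoxyethylidene)-14-[(4S)-4-benzyl-2-oxo-1,3-oxazolidin-3-yl]-6,10-dimethyl-14-oxotetradeca-5,9-dienoate | CC(=O)OC/C=C(\C(=O)OC)CC/C=C(\C)CC/C=C(/C)CCCC(=O)N1[C@@H](Cc2ccccc2)COC1=O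
F3 | step 7 | methyl (1Z,4R,7Z,11E)-4-{[(4S)-4-benzyl-2-oxo-1,3-oxazolidin-3-yl]carbonyl}-7,11-dimethylcyclotetradeca-1,7,11-triene-1-carboxylate | O=C(N1[C@@H](Cc2ccccc2)COC1=O)[C@H]1C/C=C(\C(=O)OC)CC/C=C(\C)CC/C=C(/C)CC1
F4 | step 7 | methyl (1Z,4R,7Z,11E)-4-[(ethylsulfanyl)carbonyl]-7,11-dimethylcyclotetradeca-1,7,11-triene-1-carboxylate | CCSC(=O)[C@H]1C/C=C(\C(=O)OC)CC/C=C(\C)CC/C=C(/C)CC1
F5 | step 7 | (4-methylpent-3-en-1-yl)zinc chloride | CC(C)=CCC[Zn]Cl
F6 | step 1 | 4-iodo-1,1-dimethoxybutane | COC(CCCI)OC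
F7 | step 1 | (4,4-dimethoxybutyl)zinc iodide | COC(CCC[Zn]I)OC
F8 | step 1 | (3Z)-4-iodopenta-1,3-diene | C=C/C=C(/C)I
F9 | step 4 | (3E,7Z)-1-iodo-12,12-dimethoxy-4,8-dimethyldodeca-3,7-diene | ICC/C=C(\C)CC/C=C(/C)CCCC(OC)OC
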